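We read this flask at 90 min, so we ask how many half-lives of its rise fit into that time.

the same everywhere: D 0.91 M
- violet: J 1.09 M; the very flask that is asked about, followed so far
- green: J 2.2 M; run made earlier
- flask: J 1.09 M; time 1.5 h; volume of the second phase over the first 1.0

- violet (time / min: Q / %): 10.0: 21.7; 20.0: 24.6; 25.0: 24.5; 40.0: 23.8
- green (time / min: Q / %): 5.00: 26.6; 12.0: 32.1; 25.0: 34.0; 40.0: 33.1

(each reading ± 0.5 percentage points)

- in the second phase: J; everything else is in the first
- charges count per volume of the first phase; a concentration in a rate is the amount of a species over the volume of its own phase; every rate counts per litre of the first phase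
- the earlier runs hold the two phases in the same ratio of volumes as the flask asked about

- Thursday's: doubling the transfer coefficient of J, all else as stated
- Sunday's: doubling the amount of J, all else as stated

* Q at 1.5 h, in percent of the D charged
* the change that raises the amount of Q at 1.5 h, in percent of the D charged most ("none" if none brings more than 2 percentage points) (Thursday's / Sunday's / none)
* amount of Q at 1.5 h, in percent of the D charged, after Sunday's

The fastest rung is the rise. Violet shows Q at 21.7% after 10.0 min and 24.5% after 25.0 min, and from that gap we get the time in which the distance to the plateau halves, our rise half-life 3.20 min. This is a reading, since the gap of 2.8 percentage points carries a scatter of 0.5 points. Green, read the same way at 12.0 min, gives 2.88 min.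

On the next rung, violet falls 0.8 points from 20.0 min to 40.0 min, while two readings differ by 0.71 points from scatter, so we see no slower step.

The last rung is the asked time, which holds 28.2 half-lives. We therefore commit to the mean of violet's last readings, 24.3%. Sunday's change gives 2.18 M of J, close to green's 2.2 M, so we take green's late mean, 33.6%. Thursday's change hurries a rise that ends long before the reading, so we expect little from it.

The forecast gives 22% (20.3% to 23.9%), which is lower than ours, as it reads the sag as “a slow drain on Q”. It picks Sunday's, with 30.5% (28% to 33.2%).

The flask gives 24.9% and, after Sunday's change, 33.6%, a gain of 8.7 points against 0.0052 points for Thursday's. Both values lie above the forecast's ranges, by 1 point and 0.40 points, and its pick of Sunday's is right.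

    L + Q → Z (k = 0.130 /M/min)
    L + Q → E (k = 0.280 /M/min)
    L → X (k = 0.730 /min)
    L ⇌ J, rate k4*([L] - [J]/K4) per volume of the first phase (partition coefficient = 1.30, kL = 0.330 /min)
    D + L → Q (k = 0.360 /M/min)
    2 D → G (k = 8.00 × 10⁻⁵ /M/min)

At 0.150 h our half-life leaves 14.2% of the rise open, and J, the limiting reagent here, stands at 18.0% of its own charge. At 1.5 h J is at 0%, with D at 68%. The neighbour with D at 2.3 M has the same J charge, but no run shows its rise, so we do not carry our count over. Its cL has reached 1.75 × 10⁻⁹ M at 1.50 h, which is 29.2 halvings below the 1.09 M of J charged, one per 3.08 min, against one per 3.44 min in this flask and our 3.20 min read from violet. Its J stands at 0%, and its Q at 19.2%.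

All runs are calculated from invented constants, and the scatter is random.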